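Assumption: the target has no stereogenic element (it is achiral), so no enantiocontrol is needed; the single transient stereocentre in 8 and in 9 is racemic and is erased in the same flask.

**Retrosynthetic overview**
1. Target 11 ⇐ bis-methyl ether 10 by global O-demethylation.
2. 10 ⇐ aryloxy-p-quinone 6 + methyl 3-nitropropanoate 7: the nitronate of 7 serves as an acrylate β-anion (homoenolate-type d3) equivalent and forms C4–C4a on an electrophilic quinone carbon; the two quinone carbonyls become the lactone oxygen and the 6-OH.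
3. 6 ⇐ isoscopoletin 2 + 2-bromo-6-methoxy-1,4-benzoquinone 5 (C–O bond by addition–elimination).
4. 2 ⇐ esculetin 1 (selective 7-O-methylation); 5 ⇐ 5-bromovanillin 3 (Dakin oxidation, then oxidation to the quinone).
5. Ring order: northern coumarin bought intact → quinone ring from the aromatic aldehyde → southern pyranone ring closed last in the key step.

**Route**

Step 1
Reactants: 1 esculetin (6,7-dihydroxycoumarin)
Product: 2 isoscopoletin (6-hydroxy-7-methoxycoumarin)
Conditions: MeI (1.1 equiv), NaHCO3 (1.5 equiv), DMF, 35 °C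
Reagents that add atoms: iodomethane, CI
Why: Regioselective Williamson etherification: the 7-OH is conjugated through C4a–C4=C3 to the lactone carbonyl (pKa about 7.5) and is the only phenol that bicarbonate deprotonates, so methylation goes to O-7 and the 6-OH stays free.

Step 2
Reactants: 3 5-bromovanillin (3-bromo-4-hydroxy-5-methoxybenzaldehyde)
Product: 5 2-bromo-6-methoxy-1,4-benzoquinone, via bromomethoxyhydroquinone 4 (not isolated)
Conditions: 30% H2O2 (1.3 equiv), 1 M NaOH (1.1 equiv), THF–H2O, 0 °C → rt; HCl to pH 3, extract (CH2Cl2); then NaIO4 (1.2 equiv), CH2Cl2–H2O, rt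
Reagents that add atoms: hydrogen peroxide, OO
Why: Dakin oxidation of the para-hydroxybenzaldehyde (aryl migration in the peroxide adduct, then formate hydrolysis) gives hydroquinone 4, which periodate dehydrogenates to the p-quinone without touching Br or OMe.

Step 3
Reactants: 2 isoscopoletin; 5 2-bromo-6-methoxy-1,4-benzoquinone
Product: 6 2-methoxy-6-[(7-methoxy-2-oxo-2H-chromen-6-yl)oxy]-1,4-benzoquinone
Conditions: K2CO3 (1.1 equiv), MeCN, 0 °C → rt
Reagents that add atoms: none
Why: Addition–elimination on a haloquinone (vinylogous acyl substitution): the 6-phenoxide of 2 adds to the bromine-bearing carbon (β to the C-4 carbonyl) and bromide, a far better leaving group than methoxide, is expelled.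

Step 4
Reactants: 6 2-methoxy-6-[(7-methoxy-2-oxo-2H-chromen-6-yl)oxy]-1,4-benzoquinone; 7 methyl 3-nitropropanoate
Product: 10 6-hydroxy-7-methoxy-5-[(7-methoxy-2-oxo-2H-chromen-6-yl)oxy]coumarin, via nitro ester hydroquinone 8 (not isolated), via nitrodihydrocoumarin 9 (not isolated)
Conditions: 7 (1.2 equiv), Et3N (0.2 equiv), MeCN, −20 °C → rt; then TsOH·H2O (0.5 equiv), PhMe, 4 Å MS, 80 °C; then DBU (2.5 equiv), 0 °C → rt; aq. HCl work-up
Reagents that add atoms: none
Why: Proposed new method: the nitronate of 7, an acrylate β-anion (homoenolate-type d3) equivalent, adds in Michael fashion to quinone C-3 (the C–H carbon next to the weaker aryloxy donor and para to the methoxy-bearing carbon, matching the usual C-5 attack on 2-methoxy-1,4-benzoquinone), enolisation gives hydroquinone 8, acid-catalysed lactonisation onto the only ortho phenol gives dihydrocoumarin 9 and so fixes the cis ring geometry before DBU-mediated E1cB loss of HNO2 gives coumarin 10; the closest known reaction types are base-mediated conjugate addition of nitroalkanes to quinones and the use of 3-nitropropanoates as β-acrylate anion equivalents (Michael addition, then DBU elimination of nitrous acid).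

Step 5
Reactants: 10 6-hydroxy-7-methoxy-5-[(7-methoxy-2-oxo-2H-chromen-6-yl)oxy]coumarin
Product: 11 6,7-dihydroxy-5-[(7-hydroxy-2-oxo-2H-chromen-6-yl)oxy]-2H-chromen-2-one (target)
Conditions: BBr3 (6 equiv), CH2Cl2, −78 °C → rt; MeOH then H2O quench
Reagents that add atoms: none
Why: Lewis-acid ether cleavage (BBr3 demethylation): bromide attacks the O-methyl carbon of each borane-complexed aryl methyl ether, while the diaryl ether (no sp3 carbon) and both coumarin lactones survive, as in the standard scoparone-to-esculetin demethylation.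

**Compound list**
1 | esculetin (6,7-dihydroxycoumarin) | O=c1ccc2cc(O)c(O)cc2o1 | starting material
2 | isoscopoletin (6-hydroxy-7-methoxycoumarin) | COc1cc2oc(=O)ccc2cc1O | intermediate
3 | 5-bromovanillin (3-bromo-4-hydroxy-5-methoxybenzaldehyde) | COc1cc(C=O)cc(Br)c1O | starting material
4 | 2-bromo-6-methoxybenzene-1,4-diol | COc1cc(O)cc(Br)c1O | intermediate
5 | 2-bromo-6-methoxy-1,4-benzoquinone | COC1=CC(=O)C=C(Br)C1=O | intermediate
6 | 2-methoxy-6-[(7-methoxy-2-oxo-2H-chromen-6-yl)oxy]-1,4-benzoquinone | COC1=CC(=O)C=C(Oc2cc3ccc(=O)oc3cc2OC)C1=O | intermediate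
7 | methyl 3-nitropropanoate | COC(=O)CC[N+](=O)[O-] | starting material
8 | methyl 3-{3,6-dihydroxy-4-methoxy-2-[(7-methoxy-2-oxo-2H-chromen-6-yl)oxy]phenyl}-3-nitropropanoate (racemic) | COC(=O)CC(c1c(O)cc(OC)c(O)c1Oc1cc2ccc(=O)oc2cc1OC)[N+](=O)[O-] | intermediate
9 | 6-hydroxy-7-methoxy-5-[(7-methoxy-2-oxo-2H-chromen-6-yl)oxy]-4-nitro-3,4-dihydrocoumarin (racemic) | COc1cc2OC(=O)CC([N+](=O)[O-])c2c(Oc2cc3ccc(=O)oc3cc2OC)c1O | intermediate
10 | 6-hydroxy-7-methoxy-5-[(7-methoxy-2-oxo-2H-chromen-6-yl)oxy]coumarin | COc1cc2oc(=O)ccc2c(Oc2cc3ccc(=O)oc3cc2OC)c1O | intermediate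
11 | 6,7-dihydroxy-5-[(7-hydroxy-2-oxo-2H-chromen-6-yl)oxy]-2H-chromen-2-one (CNP0197949.0) | O=c1ccc2cc(Oc3c(O)c(O)cc4oc(=O)ccc34)c(O)cc2o1 | target

**Totals**
Total steps: 5. Longest linear sequence: 4 (1 → 2 → 6 → 10 → 11, or 3 → 5 → 6 → 10 → 11).

**Steps most likely to fail**

Step 4 is the most likely to fail. The nitronate may attack the aryloxy-bearing carbon and expel the coumarinyl oxide, may add at C-5 instead of C-3, or HNO2 may be lost before lactonisation to give an (E)-cinnamate that does not close. The fallback sets out from 6 and comes back at 10. Reduction of 6 with aqueous Na2S2O4 (EtOAc–H2O, rt) gives 2-methoxy-6-[(7-methoxy-2-oxo-2H-chromen-6-yl)oxy]benzene-1,4-diol F1, so the ring becomes the nucleophile. Pechmann-type hydroarylation–lactonisation with ethyl propiolate (ZnCl2, dioxane, 90 °C) then takes place at the only phenol with free ortho positions, para to the methoxy group, and gives 10 directly.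

Step 3 is the second risk. The phenoxide may add to a C–H position of the bromoquinone, or redox and double-substitution side reactions may dominate. The fallback sets out from 2 and comes back at 6. SNAr of 2 on commercial 3-fluoro-2-nitroanisole (K2CO3, DMF, 80 °C) gives 7-methoxy-6-(3-methoxy-2-nitrophenoxy)coumarin F2. Fe/NH4Cl (EtOH–H2O, 70 °C) reduces the nitro group to give 6-(2-amino-3-methoxyphenoxy)-7-methoxycoumarin F3. Teuber oxidation with Fremy's salt (KH2PO4 buffer, acetone–H2O, rt) turns this aniline, which has a free para position, into quinone 6.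

Step 1 is the third risk. Over-methylation to scoparone, or some methylation at O-6, would give mixtures that are hard to separate. The fallback sets out from 1 and comes back at 2. Ac2O/pyridine gives 6,7-diacetoxycoumarin F4. Mild methanolysis (NaHCO3, MeOH, 0 °C) removes the more activated 7-acetate, whose phenoxide is the better leaving group, and gives 6-acetoxy-7-hydroxycoumarin F5. Base-free methylation with TMSCHN2 (MeOH–toluene, rt), which avoids acyl migration, gives 6-acetoxy-7-methoxycoumarin F6. K2CO3/MeOH then releases 2.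

**Further compounds**
F1 | step 4 | 2-methoxy-6-[(7-methoxy-2-oxo-2H-chromen-6-yl)oxy]benzene-1,4-diol | COc1cc(O)cc(Oc2cc3ccc(=O)oc3cc2OC)c1O
F2 | step 3 | 7-methoxy-6-(3-methoxy-2-nitrophenoxy)coumarin | COc1cc2oc(=O)ccc2cc1Oc1cccc(OC)c1[N+](=O)[O-]
F3 | step 3 | 6-(2-amino-3-methoxyphenoxy)-7-methoxycoumarin | COc1cc2oc(=O)ccc2cc1Oc1cccc(OC)c1N
F4 | step 1 | 6,7-diacetoxycoumarin | CC(=O)Oc1cc2ccc(=O)oc2cc1OC(C)=O
F5 | step 1 | 6-acetoxy-7-hydroxycoumarin | CC(=O)Oc1cc2ccc(=O)oc2cc1O
F6 | step 1 | 6-acetoxy-7-methoxycoumarin | CC(=O)Oc1cc2ccc(=O)oc2cc1OC
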